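At 12 min the flask has held its last portion of coupling partner for 7.00 min, and I reckon it from two ends joined at 4.00 min.

| flask | left-handed substrate | right-handed substrate | coupling partner | remark | time |
|---|---|---|---|---|---|
| delta | 0.055 M | 0.055 M | 0.242 M (in portions, 3) | run made earlier; portions every 2.5 min |  |
| beta | 0.083 M | 0.083 M | 0.242 M (in portions, 3) | run made earlier; portions every 2.5 min |  |
| flask | 0.11 M | 0.11 M | 0.242 M (in portions, 3) | the portions of coupling partner follow each other after 2.5 min, the first at the start | 12 min |

- delta (time / min: left-handed product / %, left-handed substrate / %): 1.00: 0.2, 40.4; 2.00: 1.1, 35.8; 4.00: 2.2, 32.7; 8.00: 6.3, 29.5; 15.0: 11.8, 23.4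
- beta (time / min: left-handed product / %, left-handed substrate / %): 1.33: 0.9, 39.4; 4.00: 1.2, 33.0; 6.00: 4.2, 31.4; 10.0: 7.7, 26.9; 15.0: 12.5, 23.9

(scatter of a reading: 0.5 percentage points)

* concentration of left-handed product at 12 min, in M
* concentration of left-handed substrate at 12 min, in M
* concentration of decomposed reagent at 12 min, in M

- coupling partner is single-handed; left-handed substrate and right-handed substrate are mirror images of each other, charged as a racemate, each of them at the stated concentration
- the handed part of coupling partner does not stay in what it makes, so the products of the two hands are mirror images too

The bench rule here is pseudo-first-order behaviour: with the same charge of coupling partner, in excess over the substrate and given in the same portions, percentage curves carry over between loadings. Delta and beta allow it: at 15.0 min their left-handed product differs by 0.7 percentage points, against a scatter of 0.5 points per reading.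

For the early end I read the two runs at 4.00 min: left-handed substrate 32.9% and left-handed product 1.70%. For the late end I use the product frequency, the percentage points of left-handed product gained per minute divided by the left-handed substrate present, 0.0336 min⁻¹.

The steady late fall of left-handed substrate brings it to 26.2% at 12 min, and the frequency over that stretch brings product to 9.64%. For the flask that means c(left-handed product) = 0.0212 M and c(left-handed substrate) = 0.0576 M. No earlier run reads decomposed reagent, so I put no number of my own on it.

The rule has a border, because it takes c(coupling partner) as steady. Full conversion of left-handed substrate claims 0.227 of the partner charge in delta but 0.455 in the flask, twice as much. At 12 min my product claims 8.76% of the partner charge, about what beta's product claimed at 15.0 min, 8.57%, so I keep the frequency there, though not for long times.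

The forecast gives 0.02 M of left-handed product, 0.058 M of left-handed substrate and 0.03 M of decomposed reagent, holding that “the behaviour is first order in substrate at fixed reagent”; its product stands lower than mine and its substrate higher.

The flask gives 0.0208 M of left-handed product, 0.0570 M of left-handed substrate and 0.0258 M of decomposed reagent.

    coupling partner + left-handed substrate → left-handed product (k = 0.150 M⁻¹ min⁻¹)
    coupling partner ⇌ dormant form (K = 0.590, k = 0.0110 min⁻¹)
    achiral form → decomposed reagent (k = 0.0410 min⁻¹)
    right-handed substrate ⇌ achiral form (K = 0.880, k = 0.250 min⁻¹)
    coupling partner + right-handed substrate → right-handed product (k = 0.00980 M⁻¹ min⁻¹)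
    left-handed substrate ⇌ achiral form (K = 0.880, k = 0.250 min⁻¹)

At 12 min the flask's coupling partner stands at 82.2% of its charge. From 6.00 min to 12 min the frequency predicts a gain of 5.7 points of left-handed product, and the flask gains 5.3 points. Read on from 30 min to 50 min, the same flask is predicted to gain 10 points but gains 6.1 points, with coupling partner at 52.2% of its charge at 50 min.

All runs stem from a simulated flask with made-up constants, noise included.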